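**Plan**
1. Cuts: the last step traces all four phenols back to benzyl ethers and both ArCH2–CH2Ar bridges back to stilbene C=C bonds. The ring C/ring D bridge C=C is then cut into two aryl aldehyde carbons, the ring B–O bond of the diaryl ether by Ullmann coupling, and the ring A/ring B alkene by Horner–Wadsworth–Emmons (HWE) olefination.
2. Enabling feature: the bond made in the key step lies between two benzylic CH2 carbons, one on ring C (para to the ring C OH, meta to the diaryl ether O) and one on ring D (ortho to a hydroquinone OH). Each corresponds to a non-enolisable ArCH=O carbon, and each arene can stabilise a benzylic carbanion.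
3. Key event: the two formyl carbons have the same (electrophilic) polarity. They are joined by reversing the polarity of the ring D aldehyde as its N–H hydrazone in a Ru(II)-catalysed reductive carbonyl cross-coupling that gives the alkene, N2 and water.
4. Forward order: all four benzene rings are bought, none is built. HWE joins A to B, Ullmann etherification joins B–O–C, the carbonyl cross-coupling joins C to D, and one hydrogenation saturates both bridges and frees the four phenols.
5. Stereochemistry: the target has no stereogenic element, so nothing is set; the alkene geometries of the intermediates are erased in the last step.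

Key step: step 6

Remark: the target has no stereocentre, axis or double bond, so it is achiral and the "single enantiomer" is simply the compound itself.

**Step 1**
Reactants: 1 3-(benzyloxy)benzaldehyde; 2 diethyl (4-bromobenzyl)phosphonate
Product: 3 (E)-1-(benzyloxy)-3-[2-(4-bromophenyl)ethenyl]benzene
Conditions: KOtBu, THF, 0 °C → rt
Reagents that add atoms: none
Why: Horner–Wadsworth–Emmons olefination of a non-enolisable aryl aldehyde with a benzylic phosphonate anion should give the (E)-stilbene; the aryl bromide and benzyl ether are inert to KOtBu at this temperature.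

**Step 2**
Reactants: 4 3,4-dihydroxybenzaldehyde
Product: 5 4-(benzyloxy)-3-hydroxybenzaldehyde
Conditions: BnBr (1.0 equiv), NaHCO3, NaI (cat.), DMF, 40 °C
Reagents that add atoms: benzyl bromide, BrCc1ccccc1
Why: Williamson etherification under weak base; only the more acidic 4-OH (para to the formyl group) is deprotonated by NaHCO3, so mono-benzylation should occur there, as is well precedented for this catechol aldehyde.

**Step 3**
Reactants: 3 (E)-1-(benzyloxy)-3-[2-(4-bromophenyl)ethenyl]benzene; 5 4-(benzyloxy)-3-hydroxybenzaldehyde
Product: 6 4-(benzyloxy)-3-{4-[(E)-2-(3-(benzyloxy)phenyl)ethenyl]phenoxy}benzaldehyde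
Conditions: CuI (cat.), N,N-dimethylglycine·HCl (cat.), Cs2CO3, dioxane, 100 °C, Ar
Reagents that add atoms: none
Why: Ullmann-type Cu(I)/amino acid-promoted C–O coupling of a phenol with an unactivated aryl bromide, a standard diaryl ether construction for isovanillin-type phenols; the aldehyde, stilbene and benzyl ethers should tolerate Cs2CO3 and copper.

**Step 4**
Reactants: 7 2,5-dihydroxybenzaldehyde
Product: 8 2,5-bis(benzyloxy)benzaldehyde
Conditions: BnBr (2.4 equiv), K2CO3, DMF, 60 °C
Reagents that add atoms: benzyl bromide, BrCc1ccccc1
Why: double Williamson etherification; K2CO3 in warm DMF should also alkylate the hydrogen-bonded 2-OH.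

**Step 5**
Reactants: 8 2,5-bis(benzyloxy)benzaldehyde
Product: 9 (E)-[2,5-bis(benzyloxy)benzylidene]hydrazine (the N-unsubstituted hydrazone of 8)
Conditions: N2H4·H2O (3 equiv), EtOH, 0 °C → rt (8 added slowly); aqueous wash, dried, used at once without purification
Reagents that add atoms: hydrazine (as the monohydrate), NN
Why: condensation of an aryl aldehyde with excess hydrazine should give the N–H hydrazone, the excess and slow addition suppressing azine formation; free hydrazine is washed out so that it cannot reach aldehyde 6 in step 6.

**Step 6**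
Reactants: 6 4-(benzyloxy)-3-{4-[(E)-2-(3-(benzyloxy)phenyl)ethenyl]phenoxy}benzaldehyde; 9 (E)-[2,5-bis(benzyloxy)benzylidene]hydrazine (1.3 equiv)
Product: 10 1,4-bis(benzyloxy)-2-[(E)-2-(4-(benzyloxy)-3-{4-[(E)-2-(3-(benzyloxy)phenyl)ethenyl]phenoxy}phenyl)ethenyl]benzene
Conditions: [Ru(p-cymene)Cl2]2 (cat.), dmpe (cat.), KOtBu (cat.), THF, 45 °C, Ar
Reagents that add atoms: none
Why: The Ru(II)/dmpe complex binds the deprotonated N–H hydrazone 9 through nitrogen together with aldehyde 6, and the hydrazone carbon (the future ring D benzylic carbon) attacks the formyl carbon of 6 (the future ring C benzylic carbon) in a six-membered chair-like transition state, so that an aldehyde carbon acts as a carbanion equivalent. Base-induced loss of N2 from the resulting β-alkoxy diazene (Wolff–Kishner type) leaves a benzylic carbanion stabilised by ring D, which expels the β-hydroxide (E1cB) to give the stilbene, with N2 and water as the only coproducts. The closest known reaction type is the Ru(II)-catalysed, hydrazine-mediated reductive cross-coupling of two aromatic carbonyl compounds to an olefin, a polarity-reversed and cross-selective counterpart of the McMurry coupling. No ring is closed and no stereocentre is formed; the E alkene is expected as the conjugated, less hindered isomer, but its geometry is of no consequence because step 7 saturates it. The selectivity needed is cross-coupling over homo-coupling and azine formation, and it is secured because only 8 was converted into a hydrazone beforehand and free hydrazine was removed, so 9 is the only carbanion source and 6 the only carbonyl electrophile, and neither partner is enolisable. The benzyl ethers, the diaryl ether and the first stilbene should be inert to the catalytic base at 45 °C.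

**Step 7**
Reactants: 10 1,4-bis(benzyloxy)-2-[(E)-2-(4-(benzyloxy)-3-{4-[(E)-2-(3-(benzyloxy)phenyl)ethenyl]phenoxy}phenyl)ethenyl]benzene
Product: 11 2-[2-(4-hydroxy-3-{4-[2-(3-hydroxyphenyl)ethyl]phenoxy}phenyl)ethyl]benzene-1,4-diol (target)
Conditions: H2 (1 atm), 10% Pd/C, THF/MeOH, rt; filtration and concentration under Ar
Reagents that add atoms: none
Why: heterogeneous hydrogenation over Pd/C should saturate both stilbene C=C bonds and hydrogenolyse the four O-benzyl groups in one operation, while the diaryl ether and the arene rings stay untouched at 1 atm and rt; no stereocentre is formed.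

**Compound list**
1 | 3-(benzyloxy)benzaldehyde | O=Cc1cccc(OCc2ccccc2)c1 | starting material
2 | diethyl (4-bromobenzyl)phosphonate | CCOP(=O)(Cc1ccc(Br)cc1)OCC | starting material
3 | (E)-1-(benzyloxy)-3-[2-(4-bromophenyl)ethenyl]benzene | Brc1ccc(/C=C/c2cccc(OCc3ccccc3)c2)cc1 | intermediate
4 | 3,4-dihydroxybenzaldehyde | O=Cc1ccc(O)c(O)c1 | starting material
5 | 4-(benzyloxy)-3-hydroxybenzaldehyde | O=Cc1ccc(OCc2ccccc2)c(O)c1 | intermediate
6 | 4-(benzyloxy)-3-{4-[(E)-2-(3-(benzyloxy)phenyl)ethenyl]phenoxy}benzaldehyde | O=Cc1ccc(OCc2ccccc2)c(Oc2ccc(/C=C/c3cccc(OCc4ccccc4)c3)cc2)c1 | intermediate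
7 | 2,5-dihydroxybenzaldehyde | O=Cc1cc(O)ccc1O | starting material
8 | 2,5-bis(benzyloxy)benzaldehyde | O=Cc1cc(OCc2ccccc2)ccc1OCc1ccccc1 | intermediate
9 | (E)-[2,5-bis(benzyloxy)benzylidene]hydrazine | N/N=C/c1cc(OCc2ccccc2)ccc1OCc1ccccc1 | intermediate
10 | 1,4-bis(benzyloxy)-2-[(E)-2-(4-(benzyloxy)-3-{4-[(E)-2-(3-(benzyloxy)phenyl)ethenyl]phenoxy}phenyl)ethenyl]benzene | c1ccccc1COc1ccc(OCc2ccccc2)c(/C=C/c2ccc(OCc3ccccc3)c(Oc3ccc(/C=C/c4cccc(OCc5ccccc5)c4)cc3)c2)c1 | intermediate
11 | 2-[2-(4-hydroxy-3-{4-[2-(3-hydroxyphenyl)ethyl]phenoxy}phenyl)ethyl]benzene-1,4-diol | Oc1cccc(CCc2ccc(Oc3cc(CCc4cc(O)ccc4O)ccc3O)cc2)c1 | target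

**Step count and risks**
Total steps: 7. Longest linear sequence: 4 steps (1 → 3 → 6 → 7; the branches 2 → 3 → 6 → 7 and 4 → 5 → 6 → 7 are equally long).

Steps most likely to fail:

1. Step 6. Exchange of the hydrazone NH2–N= unit between the two aldehydes, or azine formation, may scramble the partners or stall the catalyst, and the E1cB elimination after C–C bond formation may be incomplete. The fallback sets out from 8 (and so also bypasses step 5) and comes back at 10. NaBH4 reduction (MeOH/THF, 0 °C) gives 2,5-bis(benzyloxy)benzyl alcohol F1. PBr3 (CH2Cl2, 0 °C) gives 2,5-bis(benzyloxy)benzyl bromide F2. A Michaelis–Arbuzov reaction with triethyl phosphite (neat, 130 °C) gives diethyl [2,5-bis(benzyloxy)benzyl]phosphonate F3. HWE olefination of aldehyde 6 with F3 (KOtBu, THF, 0 °C → rt) should then give 10.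

2. Step 3. The C–O coupling of the ortho-alkoxy phenol with the unactivated aryl bromide may be slow, with competing hydrodebromination and base-induced degradation of the aldehyde at 100 °C. The fallback sets out from 3 and comes back at 6. Bromine–lithium exchange (n-BuLi, THF, −78 °C), then B(OiPr)3 and aqueous HCl, gives {4-[(E)-2-(3-(benzyloxy)phenyl)ethenyl]phenyl}boronic acid F4. Oxidative Chan–Lam–Evans coupling of F4 with phenol 5 (Cu(OAc)2, pyridine, 4 Å MS, CH2Cl2, air, rt) should give 6 at room temperature.

3. Step 7. Hydrogenolysis of the four benzyl ethers may stop short through catalyst poisoning by traces of copper, ruthenium, phosphine or hydrazine, and the hydroquinone ring may oxidise in air during filtration. The fallback sets out from 10 and comes back at 11. Diimide reduction (TsNHNH2, NaOAc, THF/H2O, reflux) saturates both alkenes without touching the benzyl ethers and gives 1,4-bis(benzyloxy)-2-[2-(4-(benzyloxy)-3-{4-[2-(3-(benzyloxy)phenyl)ethyl]phenoxy}phenyl)ethyl]benzene F5. Non-reductive debenzylation of F5 with BCl3 and pentamethylbenzene (CH2Cl2, −78 °C, acidic work-up under Ar) should give 11.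

**Further compounds**
F1 | step 6 | 2,5-bis(benzyloxy)benzyl alcohol | OCc1cc(OCc2ccccc2)ccc1OCc1ccccc1
F2 | step 6 | 2,5-bis(benzyloxy)benzyl bromide | BrCc1cc(OCc2ccccc2)ccc1OCc1ccccc1
F3 | step 6 | diethyl [2,5-bis(benzyloxy)benzyl]phosphonate | CCOP(=O)(Cc1cc(OCc2ccccc2)ccc1OCc1ccccc1)OCC
F4 | step 3 | {4-[(E)-2-(3-(benzyloxy)phenyl)ethenyl]phenyl}boronic acid | OB(O)c1ccc(/C=C/c2cccc(OCc3ccccc3)c2)cc1
F5 | step 7 | 1,4-bis(benzyloxy)-2-[2-(4-(benzyloxy)-3-{4-[2-(3-(benzyloxy)phenyl)ethyl]phenoxy}phenyl)ethyl]benzene | c1ccccc1COc1ccc(OCc2ccccc2)c(CCc2ccc(OCc3ccccc3)c(Oc3ccc(CCc4cccc(OCc5ccccc5)c4)cc3)c2)c1
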